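**Retrosynthetic overview**

- The strategy rests on ring B, a pentasubstituted benzene: C1 carries the enone, C2 OMe, C3 OH, C4 OH, C5 the C(CH3)2CH=CH2 group, C6 H. C1 to C4 map onto the four carbons of dimethyl squarate; C6 and C5 map onto an E-alkenyl unit that already carries the tertiary group.
- Chalcone C1–Cβ bond: Heck coupling of a ring B aryl triflate with the ring A aryl vinyl ketone made from 4-hydroxyacetophenone. C3 O–CH3: oxidative demethylation of a guaiacol through its ortho-quinone.
- Ring B bond C4–C5: thermal 4π ring opening and 6π ring closure of a 4-alkenyl-4-hydroxycyclobutenone, itself made from dimethyl squarate and an alkenyllithium derived from prenyl chloride.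
- Ring order: ring A is bought; ring B is the only ring formed (step 4).

Key step: step 4

Remark: the squarate adduct is made as the racemate, since its only stereocentre is destroyed in the key step; the target has no stereocentre, only the E enone double bond.

**Route**

Step 1
Reactants: 1 prenyl chloride (1-chloro-3-methylbut-2-ene)
Product: 3 2,2-dimethylbut-3-enal, via prenylmagnesium chloride 2 (not isolated)
Conditions: Mg, THF, 0 °C; N-formylpiperidine, −20 °C to rt; cold aq HCl
Reagents that add atoms: N-formylpiperidine, O=CN1CCCCC1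
Why: Bouveault aldehyde synthesis with an allylic Grignard reagent, which reacts through a six-membered SE2' transition state at its more substituted terminus and so builds the quaternary carbon; the amino alkoxide adduct lasts until the acidic quench, so no second addition occurs, and the aldehyde has no α-hydrogen through which to move into conjugation.

Step 2
Reactants: 3 2,2-dimethylbut-3-enal
Product: 4 (1E)-1-iodo-3,3-dimethylpenta-1,4-diene
Conditions: CrCl2 (6 equiv), CHI3 (2 equiv), THF, 0 °C to rt
Reagents that add atoms: iodoform, IC(I)I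
Why: Takai olefination; divalent chromium reduces iodoform to a gem-dichromium species that adds to the aldehyde, and elimination places iodine trans to the bulky quaternary carbon, so the E iodide should strongly predominate.

Step 3
Reactants: 4 (1E)-1-iodo-3,3-dimethylpenta-1,4-diene; 5 dimethyl squarate (3,4-dimethoxycyclobut-3-ene-1,2-dione)
Product: 7 racemic 4-[(1E)-3,3-dimethylpenta-1,4-dien-1-yl]-4-hydroxy-2,3-dimethoxycyclobut-2-en-1-one, via alkenyllithium 6 (not isolated)
Conditions: t-BuLi (2 equiv), Et2O, −78 °C; then 5, THF, −78 °C; aq NH4Cl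
Reagents that add atoms: none
Why: Iodine–lithium exchange keeps the E geometry and the alkenyllithium adds 1,2 to one of the two equivalent carbonyl groups of the squarate at low temperature; the carbinol centre forms as the racemate and is erased in step 4.

Step 4
Reactants: 7 racemic 4-[(1E)-3,3-dimethylpenta-1,4-dien-1-yl]-4-hydroxy-2,3-dimethoxycyclobut-2-en-1-one
Product: 10 2,3-dimethoxy-5-(2-methylbut-3-en-2-yl)benzene-1,4-diol, via dienylketene 8 (not isolated), via cyclohexadienone 9 (not isolated)
Conditions: degassed toluene, 110 °C, Ar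
Reagents that add atoms: none
Why: Heating opens the C1–C4 bond of the cyclobutenone by conrotatory 4π electrocyclic ring opening to dienylketene 8, the first stage of the known Moore-type ring expansion of 4-alkenyl-4-hydroxycyclobutenones to hydroquinones. Ring B then closes as a six-membered ring by thermal disrotatory 6π electrocyclization, which joins the ketene carbon (future C4) to the alkene carbon carrying the tertiary group (future C5), and dienone 9 enolizes to the arene. No stereocentre is kept: the carbinol centre of 7 and the sp3 carbon of 9 both become aromatic carbons. The step needs ring closure to win over capture of the ketene by the enol hydroxyl, which would give a butenolide; the donor hydroxyl rotates outward on ring opening and thereby turns the dienyl group inward, next to the ketene. The E alkene keeps the C(CH3)2CH=CH2 group on the outer side of the closing terminus, and exclusion of air keeps the electron-rich hydroquinone from going on to the quinone.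

Step 5
Reactants: 10 2,3-dimethoxy-5-(2-methylbut-3-en-2-yl)benzene-1,4-diol
Product: 11 4-hydroxy-2,3-dimethoxy-5-(2-methylbut-3-en-2-yl)phenyl trifluoromethanesulfonate
Conditions: PhNTf2 (1 equiv), Et3N, CH2Cl2, 0 °C to rt, Ar
Reagents that add atoms: N-phenylbis(trifluoromethanesulfonimide), O=S(=O)(N(c1ccccc1)S(=O)(=O)C(F)(F)F)C(F)(F)F
Why: O-sulfonylation of a phenoxide with a bulky, mild triflyl donor; the hydroxyl between OMe and H should react, while the hydroxyl between OMe and the tertiary alkyl group is shielded, the same steric bias that directs monoalkylation of tert-butylhydroquinone to the remote oxygen.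

Step 6
Reactants: 11 4-hydroxy-2,3-dimethoxy-5-(2-methylbut-3-en-2-yl)phenyl trifluoromethanesulfonate
Product: 13 3,4-dihydroxy-2-methoxy-5-(2-methylbut-3-en-2-yl)phenyl trifluoromethanesulfonate, via ortho-quinone 12 (not isolated)
Conditions: IBX, DMF, rt, dark; then aq Na2S2O4
Reagents that add atoms: 2-iodoxybenzoic acid (IBX), O=C1OI(=O)(O)c2ccccc12
Why: Oxidative demethylation of a 2-methoxyphenol: the phenol binds to pentavalent iodine, oxygen is delivered to the ortho carbon bearing OMe, loss of methanol gives the ortho-quinone, and dithionite reduces it in the same flask to the catechol; only the OMe ortho to the free hydroxyl can react, so the OMe beside the triflate stays.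

Step 7
Reactants: 13 3,4-dihydroxy-2-methoxy-5-(2-methylbut-3-en-2-yl)phenyl trifluoromethanesulfonate
Product: 14 2-methoxy-3,4-bis(methoxymethoxy)-5-(2-methylbut-3-en-2-yl)phenyl trifluoromethanesulfonate
Conditions: NaH, MOMCl, DMF, 0 °C to rt, Ar
Reagents that add atoms: chloromethyl methyl ether, COCCl
Why: Williamson-type O-alkylation of both phenoxides by a small, highly reactive electrophile that should reach even the oxygen beside the tertiary group; the acetals guard the catechol against oxidation, palladium chelation and conjugate addition in the Heck step.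

Step 8
Reactants: 15 4-hydroxyacetophenone
Product: 16 1-[4-(methoxymethoxy)phenyl]ethan-1-one
Conditions: MOMCl, i-Pr2NEt, CH2Cl2, 0 °C to rt
Reagents that add atoms: chloromethyl methyl ether, COCCl
Why: Routine O-alkylation of an acidic phenol, which removes the phenoxide that would otherwise add to the vinyl ketone made in step 9.

Step 9
Reactants: 16 1-[4-(methoxymethoxy)phenyl]ethan-1-one
Product: 20 1-[4-(methoxymethoxy)phenyl]prop-2-en-1-one, via lithium enolate 17 (not isolated), via Mannich base 18 (not isolated), via trimethylammonium iodide 19 (not isolated)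
Conditions: LiN(SiMe3)2, THF, −78 °C; Me2N=CH2+ I−, −78 °C to rt; MeI; aq NaHCO3, CH2Cl2; product kept cold over BHT
Reagents that add atoms: N,N-dimethylmethyleneiminium iodide (Eschenmoser's salt), C=[N+](C)C.[I-]
Why: α-Methylenation of a methyl ketone by Mannich reaction of its enolate, N-methylation and E1cB loss of trimethylamine, all under non-acidic conditions that the MOM ether tolerates.

Step 10
Reactants: 14 2-methoxy-3,4-bis(methoxymethoxy)-5-(2-methylbut-3-en-2-yl)phenyl trifluoromethanesulfonate; 20 1-[4-(methoxymethoxy)phenyl]prop-2-en-1-one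
Product: 21 (2E)-3-[2-methoxy-3,4-bis(methoxymethoxy)-5-(2-methylbut-3-en-2-yl)phenyl]-1-[4-(methoxymethoxy)phenyl]prop-2-en-1-one
Conditions: Pd(OAc)2 (5 mol %), dppp, Et3N, BHT (cat.), DMF, 80 °C
Reagents that add atoms: none
Why: Heck reaction of an aryl triflate with an electron-poor alkene: oxidative addition to zerovalent palladium, insertion with the aryl group going to the unsubstituted β-carbon and syn β-hydride elimination should give the E enone, while the hindered, unactivated vinyl group of the side chain should not compete.

Step 11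
Reactants: 21 (2E)-3-[2-methoxy-3,4-bis(methoxymethoxy)-5-(2-methylbut-3-en-2-yl)phenyl]-1-[4-(methoxymethoxy)phenyl]prop-2-en-1-one
Product: 22 (2E)-3-[3,4-dihydroxy-2-methoxy-5-(2-methylbut-3-en-2-yl)phenyl]-1-(4-hydroxyphenyl)prop-2-en-1-one (InflamNat:IN0234)
Conditions: 3 M aq HCl, MeOH, rt to 40 °C, Ar
Reagents that add atoms: none
Why: Acid-catalysed acetal exchange with methanol should remove all three MOM groups; the monosubstituted alkene of the 1,1-dimethylallyl group would need a secondary cation to cyclize onto the neighbouring phenol and should survive dilute acid at this temperature.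

**Compound list**

1 | prenyl chloride (1-chloro-3-methylbut-2-ene) | CC(C)=CCCl | starting material
2 | prenylmagnesium chloride | CC(C)=CC[Mg]Cl | intermediate
3 | 2,2-dimethylbut-3-enal | C=CC(C)(C)C=O | intermediate
4 | (1E)-1-iodo-3,3-dimethylpenta-1,4-diene | C=CC(C)(C)/C=C/I | intermediate
5 | dimethyl squarate (3,4-dimethoxycyclobut-3-ene-1,2-dione) | COC1=C(OC)C(=O)C1=O | starting material
6 | [(1E)-3,3-dimethylpenta-1,4-dien-1-yl]lithium | [Li]/C=C/C(C)(C)C=C | intermediate
7 | racemic 4-[(1E)-3,3-dimethylpenta-1,4-dien-1-yl]-4-hydroxy-2,3-dimethoxycyclobut-2-en-1-one | COC1=C(OC)C(O)(/C=C/C(C)(C)C=C)C1=O | intermediate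
8 | (3Z,5E)-4-hydroxy-2,3-dimethoxy-7,7-dimethylnona-1,3,5,8-tetraen-1-one (dienylketene) | O=C=C(OC)/C(OC)=C(O)\C=C\C(C)(C)C=C | intermediate
9 | racemic 4-hydroxy-2,3-dimethoxy-6-(2-methylbut-3-en-2-yl)cyclohexa-2,4-dien-1-one | C=CC(C)(C)C1C=C(O)C(OC)=C(OC)C1=O | intermediate
10 | 2,3-dimethoxy-5-(2-methylbut-3-en-2-yl)benzene-1,4-diol | C=CC(C)(C)c1cc(O)c(OC)c(OC)c1O | intermediate
11 | 4-hydroxy-2,3-dimethoxy-5-(2-methylbut-3-en-2-yl)phenyl trifluoromethanesulfonate | C=CC(C)(C)c1cc(OS(=O)(=O)C(F)(F)F)c(OC)c(OC)c1O | intermediate
12 | 2-methoxy-5-(2-methylbut-3-en-2-yl)-3,4-dioxocyclohexa-1,5-dien-1-yl trifluoromethanesulfonate (ortho-quinone) | C=CC(C)(C)C1=CC(OS(=O)(=O)C(F)(F)F)=C(OC)C(=O)C1=O | intermediate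
13 | 3,4-dihydroxy-2-methoxy-5-(2-methylbut-3-en-2-yl)phenyl trifluoromethanesulfonate | C=CC(C)(C)c1cc(OS(=O)(=O)C(F)(F)F)c(OC)c(O)c1O | intermediate
14 | 2-methoxy-3,4-bis(methoxymethoxy)-5-(2-methylbut-3-en-2-yl)phenyl trifluoromethanesulfonate | C=CC(C)(C)c1cc(OS(=O)(=O)C(F)(F)F)c(OC)c(OCOC)c1OCOC | intermediate
15 | 4-hydroxyacetophenone | CC(=O)c1ccc(O)cc1 | starting material
16 | 1-[4-(methoxymethoxy)phenyl]ethan-1-one | CC(=O)c1ccc(OCOC)cc1 | intermediate
17 | lithium 1-[4-(methoxymethoxy)phenyl]ethen-1-olate | C=C(O[Li])c1ccc(OCOC)cc1 | intermediate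
18 | 3-(dimethylamino)-1-[4-(methoxymethoxy)phenyl]propan-1-one | CN(C)CCC(=O)c1ccc(OCOC)cc1 | intermediate
19 | 3-[4-(methoxymethoxy)phenyl]-N,N,N-trimethyl-3-oxopropan-1-aminium iodide | C[N+](C)(C)CCC(=O)c1ccc(OCOC)cc1.[I-] | intermediate
20 | 1-[4-(methoxymethoxy)phenyl]prop-2-en-1-one | C=CC(=O)c1ccc(OCOC)cc1 | intermediate
21 | (2E)-3-[2-methoxy-3,4-bis(methoxymethoxy)-5-(2-methylbut-3-en-2-yl)phenyl]-1-[4-(methoxymethoxy)phenyl]prop-2-en-1-one | C=CC(C)(C)c1cc(/C=C/C(=O)c2ccc(OCOC)cc2)c(OC)c(OCOC)c1OCOC | intermediate
22 | (2E)-3-[3,4-dihydroxy-2-methoxy-5-(2-methylbut-3-en-2-yl)phenyl]-1-(4-hydroxyphenyl)prop-2-en-1-one | C=CC(C)(C)c1cc(/C=C/C(=O)c2ccc(O)cc2)c(OC)c(O)c1O | target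

**Step count**

Total steps: 11. Longest linear sequence: 9 steps (steps 1 to 7, 10 and 11); steps 8 and 9 form the side branch.

**Steps most likely to fail**

Step 4 (key step). The free hydroquinone may be lost by oxidation to the quinone at the reaction temperature or on work-up. If the bulky tertiary group slows ring closure, the ketene may instead be captured by the enol hydroxyl. The fallback sets out from 7 and returns at 11, without isolating 10.
- The tertiary hydroxyl is silylated (Et3SiOTf, 2,6-lutidine, CH2Cl2, −78 °C) to give racemic 4-[(1E)-3,3-dimethylpenta-1,4-dien-1-yl]-2,3-dimethoxy-4-[(triethylsilyl)oxy]cyclobut-2-en-1-one F1.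
- Thermolysis in toluene at reflux should give 2,3-dimethoxy-6-(2-methylbut-3-en-2-yl)-4-[(triethylsilyl)oxy]phenol F2. The silyl ether cannot lactonize, and F2 is not a free hydroquinone.
- Fluoride-triggered cleavage of the silyl ether in the presence of the triflyl donor (CsF, PhNTf2, MeCN, rt) should place the triflate on the unhindered oxygen and deliver 11.

Step 6. Ligand exchange of the hindered, triflate-deactivated phenol at iodine may be slow. The transient ortho-quinone, a vinylogous acyl triflate, may also lose its triflate to nucleophiles before it is reduced. The fallback sets out from 11 and returns at 13, and it is not oxidative.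
- BCl3 (1.1 equiv, CH2Cl2, −78 to 0 °C) binds the free phenol oxygen.
- Boron then cleaves the neighbouring O–CH3 bond intramolecularly, giving 2-chloro-4-methoxy-7-(2-methylbut-3-en-2-yl)-1,3,2-benzodioxaborol-5-yl trifluoromethanesulfonate F3.
- Aqueous work-up hydrolyses F3 to 13. The OMe beside the triflate has no neighbouring hydroxyl to direct boron to it.

Step 10. The aryl vinyl ketone may oligomerize under hot basic conditions, oxidative addition to the electron-rich triflate may be slow, and conjugate reduction may compete with β-hydride elimination. The fallback sets out from 14 and returns at 21; it replaces the Heck coupling by formylation and aldol condensation and makes step 9 unnecessary.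
- Reductive carbonylation of the triflate (Pd(OAc)2, dppp, CO 1 atm, Et3SiH, Et3N, DMF, 70 °C) should give 2-methoxy-3,4-bis(methoxymethoxy)-5-(2-methylbut-3-en-2-yl)benzaldehyde F4.
- Claisen–Schmidt condensation of F4 with ketone 16 (KOH, EtOH/H2O, rt) should give the E chalcone 21.

**Further compounds**

F1 | step 4 | racemic 4-[(1E)-3,3-dimethylpenta-1,4-dien-1-yl]-2,3-dimethoxy-4-[(triethylsilyl)oxy]cyclobut-2-en-1-one | CC[Si](CC)(CC)OC1(/C=C/C(C)(C)C=C)C(OC)=C(OC)C1=O
F2 | step 4 | 2,3-dimethoxy-6-(2-methylbut-3-en-2-yl)-4-[(triethylsilyl)oxy]phenol | C=CC(C)(C)c1cc(O[Si](CC)(CC)CC)c(OC)c(OC)c1O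
F3 | step 6 | 2-chloro-4-methoxy-7-(2-methylbut-3-en-2-yl)-1,3,2-benzodioxaborol-5-yl trifluoromethanesulfonate | C=CC(C)(C)c1cc(OS(=O)(=O)C(F)(F)F)c(OC)c2OB(Cl)Oc12
F4 | step 10 | 2-methoxy-3,4-bis(methoxymethoxy)-5-(2-methylbut-3-en-2-yl)benzaldehyde | C=CC(C)(C)c1cc(C=O)c(OC)c(OCOC)c1OCOC
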